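**Retrosynthetic overview**

1. The ester C–O bond is made last, from oleoyl chloride and the C20 allylic alcohol freed by desilylation.
2. Ring A (the only ring; C1 = stereocentre, C2=C3 = alkene, C6 = gem-dimethyl carbon) is closed by a one-flask [3+3] annulation of an acyclic (S)-α-isopropenyl methyl ketone with (3-iodopropyl)triphenylphosphonium iodide. A tertiary radical/nickel coupling makes C5–C6, and an intramolecular Wittig reaction makes C2=C3.
3. Enabling feature: the quaternary C6 and the methyl-bearing olefinic C2 both sit on the single stereocentre C1, and C3–C5 carry no functionality. An isopropenyl group and an acetyl group on one preset carbon can therefore be bridged by a bare three-carbon unit.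
4. The ketone comes from (2E,6E)-farnesol: silylation, SeO2 oxidation of the terminal (E)-methyl, Sharpless epoxidation, isopropenyl cuprate opening with inversion (sets C1), and periodate cleavage (excises the oxidised carbon and unveils the methyl ketone).
5. Ring order: one ring only, formed in step 7.

Key step: step 7

Remark on the chemistry: farnesol, oleoyl chloride, isopropenylmagnesium bromide and 1,3-diiodopropane are assumed to be commercial; dpm = 2,2,6,6-tetramethylheptane-3,5-dionate.

**Route**

Step 1
Reactants: 1 (2E,6E)-farnesol; 2 tert-butyl(chloro)diphenylsilane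
Product: 3 tert-butyldiphenyl{[(2E,6E)-3,7,11-trimethyldodeca-2,6,10-trien-1-yl]oxy}silane
Conditions: imidazole, DMF, 0 °C to rt
Reagents that add atoms: tert-butyl(chloro)diphenylsilane 2, CC(C)(C)[Si](Cl)(c1ccccc1)c1ccccc1
Why: Standard silyl ether formation at the primary allylic hydroxyl should mask it with a group expected to survive the oxidations, the Grignard reagent and the amide base of the later steps; no stereocentre is involved.

Step 2
Reactants: 3 farnesyl silyl ether; 4 tert-butyl hydroperoxide
Product: 5 (2E,6E,10E)-12-[(tert-butyldiphenylsilyl)oxy]-2,6,10-trimethyldodeca-2,6,10-trien-1-ol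
Conditions: SeO2 (cat.), salicylic acid (cat.), t-BuOOH, CH2Cl2, 0 °C to rt
Reagents that add atoms: tert-butyl hydroperoxide 4, CC(C)(C)OO
Why: Selenium dioxide allylic oxidation (ene reaction then [2,3]-sigmatropic shift) is known to hydroxylate the (E)-methyl group of a terminal isopropylidene unit of acyclic terpenoids with retention of the E geometry, so the terminal alkene should be the one functionalised.

Step 3
Reactants: 5 allylic alcohol; 4 tert-butyl hydroperoxide
Product: 6 [(2S,3S)-3-{(3E,7E)-9-[(tert-butyldiphenylsilyl)oxy]-3,7-dimethylnona-3,7-dien-1-yl}-2-methyloxiran-2-yl]methanol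
Conditions: Ti(OiPr)4 (cat.), L-(+)-diethyl tartrate (cat.), t-BuOOH, 4 Å MS, CH2Cl2, −20 °C
Reagents that add atoms: tert-butyl hydroperoxide 4, CC(C)(C)OO
Why: Sharpless asymmetric epoxidation touches only the alkene that carries the free allylic hydroxyl, and L-(+)-diethyl tartrate should direct oxygen delivery to the face that gives the (2S,3S)-epoxy alcohol, so both epoxide stereocentres are set under reagent control.

Step 4
Reactants: 6 epoxy alcohol; 7 isopropenylmagnesium bromide
Product: 8 (2R,3S,6E,10E)-12-[(tert-butyldiphenylsilyl)oxy]-2,6,10-trimethyl-3-(prop-1-en-2-yl)dodeca-6,10-diene-1,2-diol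
Conditions: isopropenylMgBr (excess), CuI (cat.), THF, −30 to 0 °C
Reagents that add atoms: isopropenylmagnesium bromide 7, CC(=C)[Mg]Br
Why: Copper-catalysed Grignard opening of the 2,3-epoxy alcohol should proceed by SN2 attack at the secondary epoxide carbon (the other is fully substituted), so inversion there installs the isopropenyl group and sets the future ring stereocentre C1 as (S), leaving a 1,2-diol.

Step 5
Reactants: 8 diol
Product: 9 (3S,6E,10E)-12-[(tert-butyldiphenylsilyl)oxy]-6,10-dimethyl-3-(prop-1-en-2-yl)dodeca-6,10-dien-2-one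
Conditions: NaIO4, THF/pH 7 buffer, 0 °C
Reagents that add atoms: none
Why: Malaprade glycol cleavage of the primary–tertiary 1,2-diol should excise the hydroxymethyl carbon as formaldehyde and unveil the methyl ketone under near-neutral conditions expected to leave the α-stereocentre and the β,γ-alkene in place.

Step 6
Reactants: 10 1,3-diiodopropane; 11 triphenylphosphine
Product: 12 (3-iodopropyl)triphenylphosphonium iodide
Conditions: excess 1,3-diiodopropane, toluene, 100 °C
Reagents that add atoms: triphenylphosphine 11, c1ccc(cc1)P(c1ccccc1)c1ccccc1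
Why: Quaternisation of triphenylphosphine by SN2 displacement of one iodide is a standard phosphonium salt synthesis, and the excess of diiodide together with precipitation of the mono-salt should suppress the bis-phosphonium salt.

Step 7
Reactants: 9 (S)-α-isopropenyl ketone; 12 (3-iodopropyl)triphenylphosphonium iodide
Product: 15 tert-butyl{[(2E,6E)-3,7-dimethyl-9-[(1S)-2,6,6-trimethylcyclohex-2-en-1-yl]nona-2,6-dien-1-yl]oxy}diphenylsilane, via keto phosphonium iodide 13 (not isolated), via phosphonium ylide 14 (not isolated)
Conditions: Mn(dpm)3 (cat.), Ni(acac)2 (cat.), PhSiH3, K2CO3, DMA/THF, rt; then NaHMDS, THF, −78 °C to rt, same flask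
Reagents that add atoms: (3-iodopropyl)triphenylphosphonium iodide 12, [I-].ICCC[P+](c1ccccc1)(c1ccccc1)c1ccccc1
Why: Proposed new method: manganese-hydride hydrogen-atom transfer to the CH2 terminus of the isopropenyl group of 9 should give the tertiary radical at the future C6, which nickel is expected to capture and couple with the primary alkyl fragment from oxidative addition of the C–I bond of 12, forging the quaternary C5–C6 bond of 13; NaHMDS then converts the phosphonium into the non-stabilised ylide 14, which closes ring A by 6-exo-trig attack of C3 on the C2 ketone and oxaphosphetane collapse to the C2=C3 alkene. The closest known reaction types are the Mn/Ni dual-catalytic Markovnikov hydroalkylation of 1,1-disubstituted olefins with alkyl iodides, which builds quaternary carbons, and the intramolecular Wittig cyclisation of ω-oxoalkylphosphonium salts; new are the phosphonium-bearing iodide as coupling partner and the telescoping of both events in one flask. No stereocentre is created: C1 is set in steps 3 and 4, is not a reacting centre and should be carried through unchanged, and the ring fixes the alkene geometry. The step needs hydrogen-atom transfer to the 1,1-disubstituted alkene in preference to the two trisubstituted chain alkenes, which the unhindered =CH2 terminus should secure as in Mukaiyama-type hydrofunctionalisations of isopropenyl groups beside trisubstituted alkenes. It also needs ylide formation without enolisation at C1, which the greater acidity of the P–CH2 protons and the shielding of the C1–H by the new quaternary carbon should secure when the base is titrated in at −78 °C.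

Step 8
Reactants: 15 cyclised silyl ether
Product: 16 (2E,6E)-3,7-dimethyl-9-[(1S)-2,6,6-trimethylcyclohex-2-en-1-yl]nona-2,6-dien-1-ol
Conditions: TBAF, THF, 0 °C to rt
Reagents that add atoms: none
Why: Fluoride-mediated cleavage of the silyl ether is expected to free the primary allylic alcohol without touching the three trisubstituted alkenes or the stereocentre.

Step 9
Reactants: 16 allylic alcohol; 17 oleoyl chloride
Product: 18 (2E,6E)-3,7-dimethyl-9-[(1S)-2,6,6-trimethylcyclohex-2-en-1-yl]nona-2,6-dien-1-yl (9Z)-octadec-9-enoate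
Conditions: Et3N, DMAP (cat.), CH2Cl2, 0 °C to rt
Reagents that add atoms: oleoyl chloride 17, CCCCCCCC/C=C\CCCCCCCC(Cl)=O
Why: DMAP-catalysed acylation of the primary allylic alcohol with the acid chloride (nucleophilic acyl substitution) should give the ester under conditions that do not isomerise the (Z)-alkene of the oleoyl chain.

**Compound list**

1 | (2E,6E)-farnesol, (2E,6E)-3,7,11-trimethyldodeca-2,6,10-trien-1-ol | OC/C=C(\C)CC/C=C(\C)CCC=C(C)C | starting material
2 | tert-butyl(chloro)diphenylsilane | CC(C)(C)[Si](Cl)(c1ccccc1)c1ccccc1 | starting material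
3 | tert-butyldiphenyl{[(2E,6E)-3,7,11-trimethyldodeca-2,6,10-trien-1-yl]oxy}silane | CC(C)(C)[Si](c1ccccc1)(c1ccccc1)OC/C=C(\C)CC/C=C(\C)CCC=C(C)C | intermediate
4 | tert-butyl hydroperoxide | CC(C)(C)OO | starting material
5 | (2E,6E,10E)-12-[(tert-butyldiphenylsilyl)oxy]-2,6,10-trimethyldodeca-2,6,10-trien-1-ol | CC(C)(C)[Si](c1ccccc1)(c1ccccc1)OC/C=C(\C)CC/C=C(\C)CC/C=C(\C)CO | intermediate
6 | [(2S,3S)-3-{(3E,7E)-9-[(tert-butyldiphenylsilyl)oxy]-3,7-dimethylnona-3,7-dien-1-yl}-2-methyloxiran-2-yl]methanol | CC(C)(C)[Si](c1ccccc1)(c1ccccc1)OC/C=C(\C)CC/C=C(\C)CC[C@@H]2O[C@@]2(C)CO | intermediate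
7 | isopropenylmagnesium bromide (prop-1-en-2-ylmagnesium bromide) | CC(=C)[Mg]Br | starting material
8 | (2R,3S,6E,10E)-12-[(tert-butyldiphenylsilyl)oxy]-2,6,10-trimethyl-3-(prop-1-en-2-yl)dodeca-6,10-diene-1,2-diol | CC(C)(C)[Si](c1ccccc1)(c1ccccc1)OC/C=C(\C)CC/C=C(\C)CC[C@@H](C(C)=C)[C@@](C)(O)CO | intermediate
9 | (3S,6E,10E)-12-[(tert-butyldiphenylsilyl)oxy]-6,10-dimethyl-3-(prop-1-en-2-yl)dodeca-6,10-dien-2-one | CC(C)(C)[Si](c1ccccc1)(c1ccccc1)OC/C=C(\C)CC/C=C(\C)CC[C@@H](C(C)=C)C(C)=O | intermediate
10 | 1,3-diiodopropane | ICCCI | starting material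
11 | triphenylphosphine | c1ccc(cc1)P(c1ccccc1)c1ccccc1 | starting material
12 | (3-iodopropyl)triphenylphosphonium iodide | [I-].ICCC[P+](c1ccccc1)(c1ccccc1)c1ccccc1 | intermediate
13 | [(5S,8E,12E)-5-acetyl-14-[(tert-butyldiphenylsilyl)oxy]-4,4,8,12-tetramethyltetradeca-8,12-dien-1-yl]triphenylphosphonium iodide | CC(C)(C)[Si](c1ccccc1)(c1ccccc1)OC/C=C(\C)CC/C=C(\C)CC[C@@H](C(C)(C)CCC[P+](c1ccccc1)(c1ccccc1)c1ccccc1)C(C)=O.[I-] | intermediate
14 | [(5S,8E,12E)-5-acetyl-14-[(tert-butyldiphenylsilyl)oxy]-4,4,8,12-tetramethyltetradeca-8,12-dien-1-ylidene]triphenylphosphorane (ylide of 13) | CC(C)(C)[Si](c1ccccc1)(c1ccccc1)OC/C=C(\C)CC/C=C(\C)CC[C@@H](C(C)(C)CCC=P(c1ccccc1)(c1ccccc1)c1ccccc1)C(C)=O | intermediate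
15 | tert-butyl{[(2E,6E)-3,7-dimethyl-9-[(1S)-2,6,6-trimethylcyclohex-2-en-1-yl]nona-2,6-dien-1-yl]oxy}diphenylsilane | CC(C)(C)[Si](c1ccccc1)(c1ccccc1)OC/C=C(\C)CC/C=C(\C)CC[C@@H]1C(C)=CCCC1(C)C | intermediate
16 | (2E,6E)-3,7-dimethyl-9-[(1S)-2,6,6-trimethylcyclohex-2-en-1-yl]nona-2,6-dien-1-ol | OC/C=C(\C)CC/C=C(\C)CC[C@@H]1C(C)=CCCC1(C)C | intermediate
17 | oleoyl chloride, (9Z)-octadec-9-enoyl chloride | CCCCCCCC/C=C\CCCCCCCC(Cl)=O | starting material
18 | (2E,6E)-3,7-dimethyl-9-[(1S)-2,6,6-trimethylcyclohex-2-en-1-yl]nona-2,6-dien-1-yl (9Z)-octadec-9-enoate | CCCCCCCC/C=C\CCCCCCCC(=O)OC/C=C(\C)CC/C=C(\C)CC[C@@H]1C(C)=CCCC1(C)C | target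

**Step count**

Total steps: 9. Longest linear sequence: 8 (steps 1 to 5, then 7 to 9).

**Steps most likely to fail**

Step 7 (Proposed new method). Nickel capture and reductive elimination at the congested tertiary radical may be slow. That would allow reverse hydrogen-atom transfer to drag the alkene into conjugation with the ketone (loss of the stereocentre), or cyclisation of the radical onto the nearest chain alkene. In the second stage, residual Si–H activated by the base may reduce the ketone before the ylide closes.
Fallback: from ketone 9, the known iron-hydride Giese-type reductive olefin coupling with acrolein (Fe(acac)3, PhSiH3, EtOH/ethylene glycol, 60 °C) would form the quaternary carbon and give (5S,8E,12E)-5-acetyl-14-[(tert-butyldiphenylsilyl)oxy]-4,4,8,12-tetramethyltetradeca-8,12-dienal F1. An intramolecular McMurry coupling of its ketone and aldehyde (TiCl3(DME)1.5, Zn–Cu couple, DME, reflux, high dilution) would then form C2=C3 and return to the route at 15.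

Step 4. The SN2 opening at a carbon next to a fully substituted epoxide carbon may be slow. Magnesium-halide-induced rearrangement or halide opening of the epoxide, or migration of the epoxide toward the primary alkoxide, may then erode regiochemical fidelity.
Fallback: from allylic alcohol 5, phosphorylation (ClP(O)(OEt)2, pyridine) would give diethyl (2E,6E,10E)-12-[(tert-butyldiphenylsilyl)oxy]-2,6,10-trimethyldodeca-2,6,10-trien-1-yl phosphate F2. A copper-catalysed enantioselective SN2' allylic substitution with vinylboronic acid pinacol ester (CuCl, chiral sulfonate-bearing imidazolinium salt as carbene precursor, NaOMe, THF) would give tert-butyl{[(2E,6E,10R)-10-ethenyl-3,7,11-trimethyldodeca-2,6,11-trien-1-yl]oxy}diphenylsilane F3. Tsuji–Wacker oxidation of its monosubstituted vinyl group alone (PdCl2, CuCl, O2, DMF/H2O) would rejoin the route at ketone 9.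

Step 5. The β,γ-unsaturated ketone may undergo double-bond migration into conjugation, with racemisation, during cleavage, work-up or storage.
Fallback: from diol 8, the iron-hydride Giese coupling with acrolein would be run before the glycol cleavage to give (5S,8E,12E)-14-[(tert-butyldiphenylsilyl)oxy]-5-[(2R)-1,2-dihydroxypropan-2-yl]-4,4,8,12-tetramethyltetradeca-8,12-dienal F4. NaIO4 cleavage would then give the keto aldehyde F1 without the labile ketone ever being formed, and the McMurry ring closure described above returns to the route at 15.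

**Further compounds**

F1 | step 7 | (5S,8E,12E)-5-acetyl-14-[(tert-butyldiphenylsilyl)oxy]-4,4,8,12-tetramethyltetradeca-8,12-dienal | CC(C)(C)[Si](c1ccccc1)(c1ccccc1)OC/C=C(\C)CC/C=C(\C)CC[C@@H](C(C)(C)CCC=O)C(C)=O
F2 | step 4 | diethyl (2E,6E,10E)-12-[(tert-butyldiphenylsilyl)oxy]-2,6,10-trimethyldodeca-2,6,10-trien-1-yl phosphate | CC(C)(C)[Si](c1ccccc1)(c1ccccc1)OC/C=C(\C)CC/C=C(\C)CC/C=C(\C)COP(=O)(OCC)OCC
F3 | step 4 | tert-butyl{[(2E,6E,10R)-10-ethenyl-3,7,11-trimethyldodeca-2,6,11-trien-1-yl]oxy}diphenylsilane | CC(C)(C)[Si](c1ccccc1)(c1ccccc1)OC/C=C(\C)CC/C=C(\C)CC[C@@H](C(C)=C)C=C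
F4 | step 5 | (5S,8E,12E)-14-[(tert-butyldiphenylsilyl)oxy]-5-[(2R)-1,2-dihydroxypropan-2-yl]-4,4,8,12-tetramethyltetradeca-8,12-dienal | CC(C)(C)[Si](c1ccccc1)(c1ccccc1)OC/C=C(\C)CC/C=C(\C)CC[C@@H](C(C)(C)CCC=O)[C@@](C)(O)CO
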